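**Plan**
- Numbering: the target is a 3,7-dioxabicyclo[3.3.0]octane, C1(OH), C2(Ar), O3, C4, C5(H), C6(Ar), O7, C8, with both aryl groups endo. C1 and C2 are neighbouring carbons that each carry oxygen (C1–OH, C2–O3), so both C–O bonds can be traced back to one syn addition of two oxygens to a C1=C2 arylidene.
- Retrosynthetic cuts, in order: the ether bonds O7–C8 and O3–C4; then C1–O and C2–O together (dihydroxylation of an E-α-arylidene-γ-lactone with C8 as carbonyl); then C2–aryl (Heck); then C5–C6 and the lactone C–O bond (allylboration/lactonisation).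
- Forward: the lactone ring C1–C5–C6–O7–C8 is made first, the second aryl is attached at C2, the alkene is dihydroxylated, hydride opens the lactone, both tetrahydrofuran rings close in one operation, and the phenols are debenzylated.
- Stereochemistry: C6 from a chiral-phosphoric-acid-controlled Re-face allylboration; C5 from the chair transition state (CH2OTBS cis to CH2B gives the cis lactone); C1 from osmylation anti to the cis C5/C6 substituents; C2 from the E geometry through suprafacial addition. The ring closures occur at CH2 carbons and touch none of the four centres.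

Key step: step 7

Notation: Ar = 4-(benzyloxy)-3-methoxyphenyl, TBS = tert-butyldimethylsilyl, pin = pinacolato; locants C1–C8 are those of the target bicycle.
Assumption: (R)-TRIP is taken to deliver the ester-substituted allylboronate to the Re face of the aryl aldehyde, the sense it shows with simple allyl and crotyl pinacolboronates; if the ester-bearing reagent responded in the opposite sense, the (S)-acid would be used.

**Step 1**
Reactants: 1 methyl acrylate; 2 (tert-butyldimethylsilyloxy)acetaldehyde
Product: 3 methyl 4-[(tert-butyldimethylsilyl)oxy]-3-hydroxy-2-methylidenebutanoate (racemic)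
Conditions: 1,4-diazabicyclo[2.2.2]octane (DABCO, 0.5 equiv), excess 1, 1,4-dioxane–H2O 1:1, rt
Reagents that add atoms: none
Why: Morita–Baylis–Hillman reaction, in which the amine adds to the acrylate and the resulting enolate attacks the activated α-silyloxy aldehyde; the carbinol centre forms as a racemate, which does not matter because it is erased in step 3.

**Step 2**
Reactants: 3 racemic Baylis–Hillman alcohol
Product: 4 methyl 3-acetoxy-4-[(tert-butyldimethylsilyl)oxy]-2-methylidenebutanoate (racemic)
Conditions: Ac2O (1.5 equiv), pyridine, 4-(dimethylamino)pyridine (5 mol %), CH2Cl2, 0 °C to rt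
Reagents that add atoms: acetic anhydride, CC(=O)OC(C)=O
Why: Standard O-acetylation of a secondary allylic alcohol, which turns the hydroxyl into the leaving group needed for allylic substitution.

**Step 3**
Reactants: 4 allylic acetate
Product: 5 methyl (2E)-4-[(tert-butyldimethylsilyl)oxy]-2-[(4,4,5,5-tetramethyl-1,3,2-dioxaborolan-2-yl)methyl]but-2-enoate (CH2OTBS trans to the ester, cis to CH2B)
Conditions: B2pin2 (1.1 equiv), Pd2(dba)3 (2.5 mol %), toluene, 50 °C
Reagents that add atoms: bis(pinacolato)diboron, CC1(C)OB(OC1(C)C)B1OC(C)(C)C(C)(C)O1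
Why: Palladium-catalysed allylic borylation, in which zerovalent palladium ionises the acetate to a 2-(methoxycarbonyl)allylpalladium acetate that transmetallates with the diboron and forms the C–B bond at the unsubstituted terminus, the trisubstituted alkene settling in the favoured geometry with CH2OTBS trans to the ester.

**Step 4**
Reactants: 5 allylboronate; 6 4-(benzyloxy)-3-methoxybenzaldehyde (O-benzylvanillin)
Product: 9 (4R,5R)-5-Ar-4-{[(tert-butyldimethylsilyl)oxy]methyl}-3-methylideneoxolan-2-one (aryl and CH2OTBS cis), via pinacol borate 7 (not isolated), via hydroxy ester 8 (not isolated)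
Conditions: (R)-TRIP [(R)-3,3′-bis(2,4,6-triisopropylphenyl)-1,1′-binaphthyl-2,2′-diyl hydrogen phosphate, 10 mol %], 4 Å molecular sieves, toluene, 0 °C to rt; aq. NaHCO3 wash; then Cs2CO3 (0.2 equiv), THF, 40 °C
Reagents that add atoms: none
Why: Chiral-phosphoric-acid-catalysed allylboration through a closed chair transition state, in which the acid activates a boronate oxygen and steers the allyl unit to the Re face of the aldehyde (C6 = R) while the CH2OTBS group, cis to CH2B and therefore axial, ends up syn to the new oxygen (C5 = R), after which base-mediated transesterification closes the lactone without ionising the electron-rich benzylic C–O bond, so aryl and CH2OTBS stay cis.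

**Step 5**
Reactants: 10 4-iodo-2-methoxyphenol
Product: 11 1-(benzyloxy)-4-iodo-2-methoxybenzene
Conditions: BnBr (1.1 equiv), K2CO3 (1.5 equiv), DMF, rt
Reagents that add atoms: benzyl bromide, BrCc1ccccc1
Why: Williamson O-benzylation of the phenoxide, which gives the aryl iodide the same phenol protection as the aldehyde.

**Step 6**
Reactants: 9 cis α-methylene lactone; 11 aryl iodide
Product: 12 (3E,4R,5R)-5-Ar-3-(Ar-methylidene)-4-{[(tert-butyldimethylsilyl)oxy]methyl}oxolan-2-one (arylidene aryl trans to the carbonyl, cis to C5)
Conditions: Pd(OAc)2 (10 mol %), Et3N (3 equiv), DMF, 80 °C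
Reagents that add atoms: none
Why: Mizoroki–Heck arylation, in which the aryl iodide adds oxidatively to zerovalent palladium formed in situ, syn carbopalladation places the aryl on the methylene carbon, and syn β-hydride elimination from the benzylic CH2 gives the conjugated exocyclic alkene with the aryl trans to the lactone carbonyl (E), as is usual for α-methylene lactones and methacrylates.

**Step 7**
Reactants: 12 E-arylidene lactone
Product: 13 (3R,4R,5R)-5-Ar-3-[(S)-Ar(hydroxy)methyl]-4-{[(tert-butyldimethylsilyl)oxy]methyl}-3-hydroxyoxolan-2-one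
Conditions: OsO4 (5 mol %), N-methylmorpholine N-oxide (2.5 equiv), acetone–H2O 8:1, rt
Reagents that add atoms: osmium tetroxide, O=[Os](=O)(=O)=O (delivers both oxygens); N-methylmorpholine N-oxide, C[N+]1([O-])CCOCC1 (stoichiometric oxygen source that regenerates it)
Why: OsO4 adds across C1=C2 in a concerted suprafacial [3+2] manner to give a glycolate of hexavalent osmium, which water hydrolyses to the syn diol while the N-oxide restores OsO4; no ring is closed, and the closest known reaction type is the catalytic OsO4/amine N-oxide dihydroxylation of α-alkylidene and α-arylidene lactones and other trisubstituted enoates. C1 is set by the choice of alkene face: the CH2OTBS group on the allylic carbon C5 and the cis aryl on C6 lie on one side of the lactone, and allylic strain with the arylidene aryl pushes CH2OTBS out of the alkene plane, so the reagent should enter from the opposite side and place C1–OH trans to both. C2 is set by the E geometry: both oxygens arrive on the same face and the aryl is cis to C5, so the carbinol carbon becomes S, the configuration that places this aryl endo once O3 is joined to C4. The step needs facial selectivity and faithful transfer of alkene geometry; the first rests on the two cis ring substituents, the second on the concerted addition. Chemoselectivity should not be an issue, since the electron-rich arenes, the benzyl ethers and the silyl ether are inert to OsO4 at room temperature.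

**Step 8**
Reactants: 13 syn-diol lactone
Product: 14 (1S,2S,3R,4R)-1,4-bis(Ar)-3-{[(tert-butyldimethylsilyl)oxy]methyl}-2-(hydroxymethyl)butane-1,2,4-triol
Conditions: LiAlH4 (4 equiv), THF, 0 °C to rt; H2O then aq. NaOH quench
Reagents that add atoms: none
Why: Hydride reduction of the lactone to the 1,4-diol (C8H2OH and C6–OH) follows deprotonation of the two free hydroxyls, which as alkoxides disfavour retro-aldol cleavage, and leaves the silyl ether, the benzyl ethers and all four stereocentres untouched.

**Step 9**
Reactants: 14 tetraol silyl ether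
Product: 15 (1S,2S,3R,4R)-1,4-bis(Ar)-2,3-bis(hydroxymethyl)butane-1,2,4-triol
Conditions: Bu4NF (1.2 equiv), THF, 0 °C to rt
Reagents that add atoms: none
Why: Fluoride-induced cleavage of the primary silyl ether under non-acidic conditions, so the ionisable benzylic carbinols are not disturbed.

**Step 10**
Reactants: 15 pentaol
Product: 17 (1S,2S,5R,6R)-2,6-bis(Ar)-3,7-dioxabicyclo[3.3.0]octan-1-ol (both aryl groups endo), via bis(methanesulfonate) 16 (not isolated)
Conditions: MsCl (2.2 equiv), pyridine, −20 °C to 0 °C, then rt
Reagents that add atoms: none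
Why: Selective sulfonylation of the two primary hydroxyls followed by double intramolecular Williamson etherification (two 5-exo-tet closures, C6–O onto C8 and C2–O onto C4), these being the only five-membered options because every other hydroxyl/sulfonate pairing would give a three- or four-membered ring, and since the benzylic oxygens attack CH2 carbons the configurations at C1, C2, C5 and C6 are retained and the cis ring fusion follows.

**Step 11**
Reactants: 17 dibenzyl ether of the target
Product: 18 (1S,2S,5R,6R)-2,6-bis(4-hydroxy-3-methoxyphenyl)-3,7-dioxabicyclo[3.3.0]octan-1-ol (CNP0138682.2)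
Conditions: H2 (1 atm), 10 % Pd on carbon, EtOAc, rt, stopped at full conversion
Reagents that add atoms: none
Why: Catalytic hydrogenolysis of the two aryl benzyl ethers, which should cleave far faster than the dialkyl benzylic C–O bonds of the bicycle in a neutral aprotic medium, so neither ring opening nor acid-type epimerisation of the endo aryl groups is expected.

**Compound list**
1 | methyl acrylate | C=CC(=O)OC | starting material
2 | (tert-butyldimethylsilyloxy)acetaldehyde | O=CCO[Si](C)(C)C(C)(C)C | starting material
3 | methyl 4-[(tert-butyldimethylsilyl)oxy]-3-hydroxy-2-methylidenebutanoate (racemic) | COC(=O)C(=C)C(O)CO[Si](C)(C)C(C)(C)C | intermediate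
4 | methyl 3-acetoxy-4-[(tert-butyldimethylsilyl)oxy]-2-methylidenebutanoate (racemic) | COC(=O)C(=C)C(OC(C)=O)CO[Si](C)(C)C(C)(C)C | intermediate
5 | methyl (2E)-4-[(tert-butyldimethylsilyl)oxy]-2-[(4,4,5,5-tetramethyl-1,3,2-dioxaborolan-2-yl)methyl]but-2-enoate | COC(=O)/C(CB1OC(C)(C)C(C)(C)O1)=C/CO[Si](C)(C)C(C)(C)C | intermediate
6 | 4-(benzyloxy)-3-methoxybenzaldehyde | COc1cc(C=O)ccc1OCc1ccccc1 | starting material
7 | pinacol borate of 8 (O-Bpin at the benzylic oxygen) | COC(=O)C(=C)[C@H](CO[Si](C)(C)C(C)(C)C)[C@@H](OB1OC(C)(C)C(C)(C)O1)c1ccc(OCc2ccccc2)c(OC)c1 | intermediate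
8 | methyl (3R,4R)-4-[4-(benzyloxy)-3-methoxyphenyl]-3-{[(tert-butyldimethylsilyl)oxy]methyl}-4-hydroxy-2-methylidenebutanoate | COC(=O)C(=C)[C@H](CO[Si](C)(C)C(C)(C)C)[C@@H](O)c1ccc(OCc2ccccc2)c(OC)c1 | intermediate
9 | (4R,5R)-5-[4-(benzyloxy)-3-methoxyphenyl]-4-{[(tert-butyldimethylsilyl)oxy]methyl}-3-methylideneoxolan-2-one | COc1cc([C@@H]2OC(=O)C(=C)[C@@H]2CO[Si](C)(C)C(C)(C)C)ccc1OCc1ccccc1 | intermediate
10 | 4-iodo-2-methoxyphenol | COc1cc(I)ccc1O | starting material
11 | 1-(benzyloxy)-4-iodo-2-methoxybenzene | COc1cc(I)ccc1OCc1ccccc1 | intermediate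
12 | (3E,4R,5R)-5-[4-(benzyloxy)-3-methoxyphenyl]-3-{[4-(benzyloxy)-3-methoxyphenyl]methylidene}-4-{[(tert-butyldimethylsilyl)oxy]methyl}oxolan-2-one | COc1cc([C@@H]2OC(=O)/C(=C/c3ccc(OCc4ccccc4)c(OC)c3)[C@@H]2CO[Si](C)(C)C(C)(C)C)ccc1OCc1ccccc1 | intermediate
13 | (3R,4R,5R)-5-[4-(benzyloxy)-3-methoxyphenyl]-3-{(S)-[4-(benzyloxy)-3-methoxyphenyl](hydroxy)methyl}-4-{[(tert-butyldimethylsilyl)oxy]methyl}-3-hydroxyoxolan-2-one | COc1cc([C@@H]2OC(=O)[C@](O)([C@@H](O)c3ccc(OCc4ccccc4)c(OC)c3)[C@@H]2CO[Si](C)(C)C(C)(C)C)ccc1OCc1ccccc1 | intermediate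
14 | (1S,2S,3R,4R)-1,4-bis[4-(benzyloxy)-3-methoxyphenyl]-3-{[(tert-butyldimethylsilyl)oxy]methyl}-2-(hydroxymethyl)butane-1,2,4-triol | COc1cc([C@H](O)[C@@H](CO[Si](C)(C)C(C)(C)C)[C@](O)(CO)[C@@H](O)c2ccc(OCc3ccccc3)c(OC)c2)ccc1OCc1ccccc1 | intermediate
15 | (1S,2S,3R,4R)-1,4-bis[4-(benzyloxy)-3-methoxyphenyl]-2,3-bis(hydroxymethyl)butane-1,2,4-triol | COc1cc([C@H](O)[C@@H](CO)[C@](O)(CO)[C@@H](O)c2ccc(OCc3ccccc3)c(OC)c2)ccc1OCc1ccccc1 | intermediate
16 | bis(methanesulfonate) of 15 at its two primary hydroxyls (C4 and C8) | COc1cc([C@H](O)[C@@H](COS(C)(=O)=O)[C@](O)(COS(C)(=O)=O)[C@@H](O)c2ccc(OCc3ccccc3)c(OC)c2)ccc1OCc1ccccc1 | intermediate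
17 | (1S,2S,5R,6R)-2,6-bis[4-(benzyloxy)-3-methoxyphenyl]-3,7-dioxabicyclo[3.3.0]octan-1-ol | COc1cc([C@@H]2OC[C@@]3(O)[C@@H]2CO[C@H]3c2ccc(OCc4ccccc4)c(OC)c2)ccc1OCc1ccccc1 | intermediate
18 | (1S,2S,5R,6R)-2,6-bis(4-hydroxy-3-methoxyphenyl)-3,7-dioxabicyclo[3.3.0]octan-1-ol | COc1cc([C@@H]2OC[C@@]3(O)[C@@H]2CO[C@H]3c2ccc(O)c(OC)c2)ccc1O | target

**Step count and risks**
Total steps: 11. Longest linear sequence: 10 (steps 1–4 and 6–11); step 5 is a one-step side branch.

Step 4. The ester-bearing allylboronate with its γ-substituent cis to CH2B is a sluggish nucleophile. The acid-catalysed addition may stall or show modest enantioselection. The cis relationship may also be lost, either through acid-promoted E/Z isomerisation of the reagent or through ionisation at the electron-rich benzylic carbon during ring closure. The fallback sets out from 5 and 6 and drops the acid. Uncatalysed allylboration in toluene at 90 °C passes through the same closed six-membered transition state in neutral medium, which secures the cis relationship but not the absolute configuration. After the same carbonate-mediated ring closure it should give the racemic cis lactone, by way of borate 7 together with the antipodal borate F1 and hydroxy ester 8 together with the antipodal hydroxy ester F2. Lactone 9 is then separated from the (4S,5S)-lactone F3 by preparative chromatography on a chiral stationary phase (amylose tris(3,5-dimethylphenylcarbamate)), and the route is rejoined at 9.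

Step 6. After carbopalladation, β-hydride elimination may turn toward the ring, where C5–H is syn to palladium, and give the endocyclic butenolide with loss of the C5 centre. A palladium hydride may also isomerise the product or erode the E geometry on which C2 depends. The fallback sets out from 9 and uses olefin cross-metathesis with commercial 4-(benzyloxy)-3-methoxystyrene (second-generation Hoveyda–Grubbs catalyst, 2,6-dichloro-1,4-benzoquinone as hydride scavenger, toluene, 60 °C). This forms the same C1=C2 bond without an alkylpalladium intermediate and, under thermodynamic control, should favour the E isomer; it comes back to the route at 12.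

Step 10. Five hydroxyls compete. Sulfonylation of a benzylic carbinol followed by ionisation would scramble C2 or C6 toward the exo-aryl series. The neopentyl C8–OH may also react slowly, so the two closures fall out of step. The fallback sets out from 14, in which C8–OH is the only primary hydroxyl, and closes the rings one at a time. MsCl (1.1 equiv) in pyridine at 0 °C should give the C8 monomethanesulfonate F4, which closes the O7–C8 ring on warming to the monocyclic tetrahydrofuran silyl ether F5. Bu4NF then frees C4–OH to give the tetrahydrofuran triol F6. A second MsCl/pyridine treatment gives the C4 methanesulfonate F7, which closes O3–C4 and returns to the route at 17.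

**Further compounds**
F1 | step 4 | antipode of borate 7 | COC(=O)C(=C)[C@@H](CO[Si](C)(C)C(C)(C)C)[C@H](OB1OC(C)(C)C(C)(C)O1)c1ccc(OCc2ccccc2)c(OC)c1
F2 | step 4 | methyl (3S,4S)-4-[4-(benzyloxy)-3-methoxyphenyl]-3-{[(tert-butyldimethylsilyl)oxy]methyl}-4-hydroxy-2-methylidenebutanoate (antipode of 8) | COC(=O)C(=C)[C@@H](CO[Si](C)(C)C(C)(C)C)[C@H](O)c1ccc(OCc2ccccc2)c(OC)c1
F3 | step 4 | (4S,5S)-5-[4-(benzyloxy)-3-methoxyphenyl]-4-{[(tert-butyldimethylsilyl)oxy]methyl}-3-methylideneoxolan-2-one (antipode of 9) | COc1cc([C@H]2OC(=O)C(=C)[C@H]2CO[Si](C)(C)C(C)(C)C)ccc1OCc1ccccc1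
F0 | step 6 | none | none
F4 | step 10 | C8 monomethanesulfonate of 14 | COc1cc([C@H](O)[C@@H](CO[Si](C)(C)C(C)(C)C)[C@](O)(COS(C)(=O)=O)[C@@H](O)c2ccc(OCc3ccccc3)c(OC)c2)ccc1OCc1ccccc1
F5 | step 10 | (3S,4R,5R)-5-[4-(benzyloxy)-3-methoxyphenyl]-3-{(S)-[4-(benzyloxy)-3-methoxyphenyl](hydroxy)methyl}-4-{[(tert-butyldimethylsilyl)oxy]methyl}oxolan-3-ol | COc1cc([C@@H]2OC[C@](O)([C@@H](O)c3ccc(OCc4ccccc4)c(OC)c3)[C@@H]2CO[Si](C)(C)C(C)(C)C)ccc1OCc1ccccc1
F6 | step 10 | (3S,4R,5R)-5-[4-(benzyloxy)-3-methoxyphenyl]-3-{(S)-[4-(benzyloxy)-3-methoxyphenyl](hydroxy)methyl}-4-(hydroxymethyl)oxolan-3-ol | COc1cc([C@@H]2OC[C@](O)([C@@H](O)c3ccc(OCc4ccccc4)c(OC)c3)[C@@H]2CO)ccc1OCc1ccccc1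
F7 | step 10 | primary (C4) methanesulfonate of F6 | COc1cc([C@@H]2OC[C@](O)([C@@H](O)c3ccc(OCc4ccccc4)c(OC)c3)[C@@H]2COS(C)(=O)=O)ccc1OCc1ccccc1
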